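**Retrosynthetic overview**
- The target is andrographolide plus one water added anti across C12=C13: the C12 hydroxyl sits on the face of the 14-OH, and H13 is anti to it. The C12–O bond is traced back to a C12–Si bond (Tamao–Fleming oxidation, retention) with silicon tied to O14.
- The resulting cis-fused oxasilolane (C12–Si and C13–H) comes from a photochemical 5-endo silyl-radical cyclisation of a 14-O-SiHPh2 ether onto the alkylidene lactone. C14 controls both new stereocentres.
- The silyl ether comes from andrographolide, with the 3,19-diol masked in the same pot as a phenylboronate that is removed during the final oxidation.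
- Ring order: rings A and B and the lactone ring (with C3, C4, C5, C9, C10, C14) are bought. The only rings made are temporary: the dioxaborinane in step 1 and the oxasilolane in step 2, both opened in step 3.

Assumption: andrographolide (bulk labdane lactone from Andrographis paniculata) is taken as a cheap commercial chiral starting material; atoms carry labdane numbering (decalin C1–C10, side chain C11–C12, lactone C13–C16).

**Route**

Step 1
Reactants: 1 andrographolide
Product: 3 14-O-(diphenylsilyl)andrographolide 3,19-O-phenylboronate, via cyclic 3,19-O-phenylboronate 2 (not isolated)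
Conditions: PhB(OH)2 (1.05 equiv), 4 Å MS, THF, 25 °C, 2 h; then Et3N (1.5 equiv), DMAP (5 mol %), Ph2SiHCl (1.1 equiv), 0 → 25 °C; filter, short plug of Et3N-deactivated silica
Reagents that add atoms: phenylboronic acid OB(O)c1ccccc1; chlorodiphenylsilane Cl[SiH](c1ccccc1)c1ccccc1
Why: Boronic ester condensation ties the 3,19-diol into a six-membered, neopentyl-glycol-type dioxaborinane (the lone 14-OH cannot form a cyclic ester), so the following O-silylation (silyl ether formation) can only take place at O14; no stereocentre is touched.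

Step 2
Reactants: 3 14-O-(diphenylsilyl)andrographolide 3,19-O-phenylboronate
Product: 4 (12R,13R,14S)-12-C,14-O-(diphenylsilanediyl)-12,13-dihydroandrographolide 3,19-O-phenylboronate (cis-fused 2,2-diphenyl-1,2-oxasilolane on the lactone)
Conditions: 4CzIPN (2,4,5,6-tetra(carbazol-9-yl)isophthalonitrile, 2 mol %), quinuclidin-3-yl acetate (20 mol %), iPr3SiSH (10 mol %), MeCN (0.01 M), Ar, 456 nm LEDs, 25 °C
Reagents that add atoms: none
Why: Proposed new method: a visible-light photoredox/hydrogen-atom-transfer 5-endo-trig silyl-radical cyclisation (net anti-hydrosilylation) of an allylic O–SiHPh2 ether onto an α-alkylidene lactone. Excited 4CzIPN oxidises the quinuclidine to its aminium radical, which (directly or through the thiyl radical) abstracts the hydridic Si–H. The nucleophilic silyl radical is held to O14 by two atoms, so it can reach the electrophilic β-carbon C12 only on the O14 face of the E-alkene, which sets 12R with Si where the hydroxyl will sit. The planar α-lactonyl radical at C13 then takes H from the thiol (or is reduced by the 4CzIPN radical anion and protonated by thiol or quinuclidinium) on the convex face, because a trans-fused 5/5 bicycle is too strained; this sets 13R with H anti to O14. The low triplet energy of 4CzIPN leaves the E-geometry and the 8(17)-methylidene alone, and high dilution suppresses intermolecular addition. The closest known reaction types are the thiol-catalysed radical-chain 5-endo cyclisation of allyloxysilanes and the intermolecular photoredox/HAT hydrosilylation of electron-poor alkenes; metal-catalysed hydrosilylation would instead give 1,4-reduction or an impossible syn addition.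

Step 3
Reactants: 4 (12R,13R,14S)-12-C,14-O-(diphenylsilanediyl)-12,13-dihydroandrographolide 3,19-O-phenylboronate
Product: 5 CNP0113086.1
Conditions: 30 % aq H2O2 (10 equiv), KF (3 equiv), KHCO3 (3 equiv), THF/MeOH 1:1, 0 → 25 °C; Na2S2O3 quench
Reagents that add atoms: hydrogen peroxide OO
Why: Tamao–Fleming oxidation: the fluoride/bicarbonate-activated alkoxysilane undergoes peroxide-induced 1,2-shift of C12 from Si to O with retention (12R kept), the Si–O14 bond is hydrolysed, and the aryl boronate is oxidised in the same pot so the 3,19-diol is released. The mildly basic medium at or below 25 °C leaves the methylidene, the lactone and the epimerisable C13 untouched.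

**Compound list**
1 | andrographolide, (3E,4S)-3-{2-[(1R,4aS,5R,6R,8aS)-6-hydroxy-5-(hydroxymethyl)-5,8a-dimethyl-2-methylidenedecahydronaphthalen-1-yl]ethylidene}-4-hydroxyoxolan-2-one | C=C1CC[C@@H]2[C@](C)(CO)[C@H](O)CC[C@@]2(C)[C@@H]1C/C=C1/C(=O)OC[C@H]1O | starting material
2 | andrographolide 3,19-O-phenylboronate (2-phenyl-1,3,2-dioxaborinane across O3 and O19, 14-OH free) | C=C1CC[C@@H]2[C@](C)(COB(c3ccccc3)O4)[C@H]4CC[C@@]2(C)[C@@H]1C/C=C1/C(=O)OC[C@H]1O | intermediate
3 | 14-O-(diphenylsilyl)andrographolide 3,19-O-phenylboronate (O14–SiHPh2) | C=C1CC[C@@H]2[C@](C)(COB(c3ccccc3)O4)[C@H]4CC[C@@]2(C)[C@@H]1C/C=C1/C(=O)OC[C@H]1O[SiH](c5ccccc5)c6ccccc6 | intermediate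
4 | (12R,13R,14S)-12-C,14-O-(diphenylsilanediyl)-12,13-dihydroandrographolide 3,19-O-phenylboronate (Si on C12, O on C14, H13 cis to H14) | C=C1CC[C@@H]2[C@](C)(COB(c3ccccc3)O4)[C@H]4CC[C@@]2(C)[C@@H]1C[C@@H]5[C@H]6C(=O)OC[C@H]6O[Si]5(c7ccccc7)c8ccccc8 | intermediate
5 | (3R,4S)-4-hydroxy-3-{(1R)-1-hydroxy-2-[(1R,4aS,5R,6R,8aS)-6-hydroxy-5-(hydroxymethyl)-5,8a-dimethyl-2-methylidenedecahydronaphthalen-1-yl]ethyl}oxolan-2-one | C=C1CC[C@@H]2[C@](C)(CO)[C@H](O)CC[C@@]2(C)[C@@H]1C[C@@H](O)[C@H]1C(=O)OC[C@H]1O | target

**Totals**
Total step count: 3. Longest linear sequence: 3.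

**Steps most likely to fail**

Step 2 (the proposed new cyclisation). The 5-endo closure may be too slow, giving intermolecular silyl-radical addition, or the C13 enolate may expel O14 to give a 14-deoxy butenolide. The fallback uses known chemistry, sets out from 1 and comes back at 5. Hydroxyl-directed Weitz–Scheffer epoxidation of 1 (tBuOOH 3 equiv, nBuLi 2 equiv, THF, −20 °C) delivers the peroxide to C12 on the O14 face through the lithium chelate and gives (12R,13S)-12,13-epoxy-12,13-dihydroandrographolide F5. Reductive Cα–O cleavage of this epoxy lactone with SmI2 (2.5 equiv) and MeOH in THF at −78 °C, with kinetic protonation of the samarium enolate anti to the 14-hydroxyl, then gives 5.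

Step 3. The two phenyl groups on silicon compete for oxidant and the hindered secondary C12–Si bond may react slowly; long exposure to basic peroxide could epimerise C13 or dehydrate back towards 1. The fallback changes the tether: it sets out from 2 (made in the flask from 1) and comes back at 5. Silylation with ClSiMe2H/Et3N gives 14-O-(dimethylsilyl)andrographolide 3,19-O-phenylboronate F6. Photocyclisation as in step 2 gives the 2,2-dimethyl oxasilolane analogue of 4, F7. Fluoride-free oxidation (H2O2, KHCO3, THF/MeOH, 0 °C) then gives 5.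

Step 1. The transient boronate may hydrolyse in part, leading to silylation at O3 or O19, or 3 may not survive the silica plug. The fallback uses an isolable protecting group, sets out from 1 and comes back at 5. 2,2-Dimethoxypropane and pyridinium p-toluenesulfonate in acetone give 3,19-O-isopropylideneandrographolide F1. Ph2SiHCl/Et3N gives 14-O-(diphenylsilyl)-3,19-O-isopropylideneandrographolide F2. The conditions of step 2 give the 3,19-O-isopropylidene analogue of oxasilolane 4, F3. H2O2/KF/KHCO3 gives the 3,19-O-isopropylidene derivative of 5, F4. AcOH/H2O (3:1, 25 °C) then releases 5.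

**Further compounds**
F1 | step 1 | 3,19-O-isopropylideneandrographolide | C=C1CC[C@@H]2[C@](C)(COC(C)(C)O4)[C@H]4CC[C@@]2(C)[C@@H]1C/C=C1/C(=O)OC[C@H]1O
F2 | step 1 | 14-O-(diphenylsilyl)-3,19-O-isopropylideneandrographolide | C=C1CC[C@@H]2[C@](C)(COC(C)(C)O4)[C@H]4CC[C@@]2(C)[C@@H]1C/C=C1/C(=O)OC[C@H]1O[SiH](c5ccccc5)c6ccccc6
F3 | step 1 | (12R,13R,14S)-12-C,14-O-(diphenylsilanediyl)-3,19-O-isopropylidene-12,13-dihydroandrographolide | C=C1CC[C@@H]2[C@](C)(COC(C)(C)O4)[C@H]4CC[C@@]2(C)[C@@H]1C[C@@H]5[C@H]6C(=O)OC[C@H]6O[Si]5(c7ccccc7)c8ccccc8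
F4 | step 1 | 3,19-O-isopropylidene derivative of the target | C=C1CC[C@@H]2[C@](C)(COC(C)(C)O4)[C@H]4CC[C@@]2(C)[C@@H]1C[C@@H](O)[C@H]1C(=O)OC[C@H]1O
F5 | step 2 | (12R,13S)-12,13-epoxy-12,13-dihydroandrographolide (oxirane oxygen on the face of the 14-OH) | C=C1CC[C@@H]2[C@](C)(CO)[C@H](O)CC[C@@]2(C)[C@@H]1C[C@H]5O[C@]56C(=O)OC[C@H]6O
F6 | step 3 | 14-O-(dimethylsilyl)andrographolide 3,19-O-phenylboronate | C=C1CC[C@@H]2[C@](C)(COB(c3ccccc3)O4)[C@H]4CC[C@@]2(C)[C@@H]1C/C=C1/C(=O)OC[C@H]1O[SiH](C)C
F7 | step 3 | (12R,13R,14S)-12-C,14-O-(dimethylsilanediyl)-12,13-dihydroandrographolide 3,19-O-phenylboronate | C=C1CC[C@@H]2[C@](C)(COB(c3ccccc3)O4)[C@H]4CC[C@@]2(C)[C@@H]1C[C@@H]5[C@H]6C(=O)OC[C@H]6O[Si]5(C)C
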